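**Plan**

1. Retrosynthesis: first the helpers are taken off (two benzyl ethers, a bromine at C7, two silyl ethers on ring D, and a seven-membered depsidone lactone whose methanolysis gives the ring E methyl ester and the ring C phenol). Then the C2–aryl bond and the C3–C3a bond of the indenone are cut in one operation, giving a ring A/ring D ynone and a ring C/ring E aryl-λ3-iodane.
2. Forward: a ring A Weinreb amide and a ring D acetylide give the open-chain ynone; ring C and ring E are joined by SNAr and tied into the depsidone. The key step puts the depsidone aryl group on C2 and closes the only new carbocycle, the cyclopentenone, through C3–C3a; methanolysis and hydrogenolysis then unveil the target.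
3. Enabling feature: ring D carries oxygen at both ortho positions and a para methyl group, which polarises the alkyne and stabilises a cation at C3. In ring A the C4 and C6 oxygens are ortho and para to C3a, so C3a is nucleophilic although C7a bears the ketone.
4. Helpers: bromine at C7 leaves only the wanted ortho position of ring A open. The lactone stops the aryl donor from cyclising onto ring E and masks one phenol and the ester. Silyl ethers on ring D offer no hydridic C–H bond to the C3 cation.
5. Stereochemistry: the target has no stereocentre, so no stereocontrol is needed.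

Key step: step 15

Assumption: the aryl–indenone axes are not defined in the given structure and are treated as not configurationally fixed; the four starting materials are taken as commercial.

**Route**

Step 1
Reactants: 1 methyl 2-bromo-3-methoxybenzoate
Product: 3 methyl 2-bromo-5-hydroxy-3-methoxybenzoate, via aryl pinacol boronate 2 (not isolated)
Conditions: [Ir(cod)(OMe)]2 (cat.), 4,4'-di-tert-butyl-2,2'-bipyridine (cat.), B2pin2, THF, 80 °C; then KHSO5, acetone–H2O, rt
Reagents that add atoms: bis(pinacolato)diboron, CC1(C)OB(OC1(C)C)B1OC(C)(C)C(C)(C)O1 (boron of 2 only); potassium peroxymonosulfate, [K+].OOS(=O)(=O)[O-] (phenol oxygen of 3)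
Why: Iridium-catalysed C–H borylation is sterically controlled and should take C5, the only C–H bond without an ortho substituent, and oxidation of the boronate in the same flask gives the phenol, so the bromine is fixed next to the methoxy group without an electrophilic halogenation of uncertain regiochemistry.

Step 2
Reactants: 3 methyl 2-bromo-5-hydroxy-3-methoxybenzoate
Product: 4 methyl 5-(benzyloxy)-2-bromo-3-methoxybenzoate
Conditions: BnBr, K2CO3, DMF, rt
Reagents that add atoms: benzyl bromide, BrCc1ccccc1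
Why: Williamson ether synthesis on the only phenol.

Step 3
Reactants: 4 methyl 5-(benzyloxy)-2-bromo-3-methoxybenzoate
Product: 5 5-(benzyloxy)-2-bromo-N,3-dimethoxy-N-methylbenzamide
Conditions: MeNH(OMe)·HCl, LiN(SiMe3)2, THF, −20 → 0 °C
Reagents that add atoms: N,O-dimethylhydroxylamine hydrochloride, CNOC.Cl
Why: Weinreb amide formation by aminolysis of the ester with the lithium amide of N,O-dimethylhydroxylamine, a reagent that does not exchange with the aryl bromide.

Step 4
Reactants: 6 2,6-dihydroxy-4-methylbenzaldehyde (atranol)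
Product: 7 2,6-bis[(tert-butyldimethylsilyl)oxy]-4-methylbenzaldehyde
Conditions: TBSCl, imidazole, DMF, rt
Reagents that add atoms: tert-butyldimethylsilyl chloride, CC(C)(C)[Si](C)(C)Cl
Why: Imidazole-promoted silylation of both phenols; silyl ethers are chosen for ring D because they carry no hydridic C–H bond that could be transferred to C3 in step 15.

Step 5
Reactants: 7 2,6-bis[(tert-butyldimethylsilyl)oxy]-4-methylbenzaldehyde
Product: 8 2-(2,2-dibromoethenyl)-1,3-bis[(tert-butyldimethylsilyl)oxy]-5-methylbenzene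
Conditions: CBr4, PPh3, Zn, CH2Cl2, 0 °C → rt
Reagents that add atoms: carbon tetrabromide, BrC(Br)(Br)Br
Why: Corey–Fuchs olefination (Wittig reaction of the dibromomethylene ylide), run with zinc so that no bromophosphonium species is present to cleave the silyl ethers.

Step 6
Reactants: 8 2-(2,2-dibromoethenyl)-1,3-bis[(tert-butyldimethylsilyl)oxy]-5-methylbenzene; 5 5-(benzyloxy)-2-bromo-N,3-dimethoxy-N-methylbenzamide
Product: 10 1-[5-(benzyloxy)-2-bromo-3-methoxyphenyl]-3-{2,6-bis[(tert-butyldimethylsilyl)oxy]-4-methylphenyl}prop-2-yn-1-one, via lithium acetylide 9 (not isolated)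
Conditions: 8, n-BuLi (2.05 equiv), THF, −78 → −20 °C; then 5, −78 → 0 °C; aq. NH4Cl
Reagents that add atoms: n-butyllithium, [Li]CCCC (lithium of 9 only)
Why: Second half of the Corey–Fuchs sequence (Fritsch–Buttenberg–Wiechell rearrangement to the lithium acetylide) followed by Weinreb ketone synthesis, in which the chelated adduct prevents over-addition and the acetylide is too weak to exchange with the aryl bromide.

Step 7
Reactants: 11 3-bromo-2-hydroxy-5-methoxybenzaldehyde
Product: 13 3-bromo-5-methoxybenzene-1,2-diol, via aryl formate 12 (not isolated)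
Conditions: 30% H2O2, NaOH, H2O–THF, 0 °C → rt; then HCl
Reagents that add atoms: hydrogen peroxide, OO
Why: Dakin oxidation of an ortho-hydroxybenzaldehyde, in which aryl migration gives the formate that is hydrolysed in the basic medium to the catechol.

Step 8
Reactants: 13 3-bromo-5-methoxybenzene-1,2-diol
Product: 14 2-bromo-4-methoxy-6-(methoxymethoxy)phenol
Conditions: NaH (2.1 equiv), DMF, 0 °C; MOMCl (1.0 equiv), −20 → 0 °C
Reagents that add atoms: chloromethyl methyl ether, COCCl
Why: Williamson-type mono-alkylation of the catechol dianion should occur at the oxygen remote from bromine, the more basic and less hindered phenoxide, as is known for 3-substituted catechols.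

Step 9
Reactants: 14 2-bromo-4-methoxy-6-(methoxymethoxy)phenol; 15 2,6-difluoro-4-methylbenzaldehyde
Product: 16 2-[2-bromo-4-methoxy-6-(methoxymethoxy)phenoxy]-6-fluoro-4-methylbenzaldehyde
Conditions: K2CO3, DMF, 85 °C (15 in excess)
Reagents that add atoms: none
Why: Nucleophilic aromatic substitution (SNAr) of a fluoride ortho to the formyl group by the phenoxide, the first substitution deactivating the ring so that mono-arylation should dominate.

Step 10
Reactants: 16 2-[2-bromo-4-methoxy-6-(methoxymethoxy)phenoxy]-6-fluoro-4-methylbenzaldehyde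
Product: 17 2-(benzyloxy)-6-[2-bromo-4-methoxy-6-(methoxymethoxy)phenoxy]-4-methylbenzaldehyde
Conditions: BnOH, NaH, THF, 0 °C → rt
Reagents that add atoms: benzyl alcohol, OCc1ccccc1
Why: Second SNAr, now by benzyloxide on the remaining fluorine ortho to the formyl group.

Step 11
Reactants: 17 2-(benzyloxy)-6-[2-bromo-4-methoxy-6-(methoxymethoxy)phenoxy]-4-methylbenzaldehyde
Product: 18 2-(benzyloxy)-6-[2-bromo-4-methoxy-6-(methoxymethoxy)phenoxy]-4-methylbenzoic acid
Conditions: NaClO2, NaH2PO4, 2-methyl-2-butene, t-BuOH–H2O, rt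
Reagents that add atoms: sodium chlorite, [Na+].[O-]Cl=O
Why: Pinnick oxidation converts the hindered, electron-rich aldehyde to the acid without Dakin-type cleavage and leaves the acetal and ethers untouched.

Step 12
Reactants: 18 2-(benzyloxy)-6-[2-bromo-4-methoxy-6-(methoxymethoxy)phenoxy]-4-methylbenzoic acid
Product: 20 1-(benzyloxy)-6-bromo-8-methoxy-3-methyl-11H-dibenzo[b,e][1,4]dioxepin-11-one, via hydroxy acid 19 (not isolated)
Conditions: HCl, MeOH–THF, 40 °C; evaporate; then (CF3CO)2O, CH2Cl2, 0 °C → rt
Reagents that add atoms: none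
Why: Acidic methanolysis of the methoxymethyl acetal frees the ring C phenol (the 2,6-disubstituted acid resists Fischer esterification), and anhydride-promoted intramolecular esterification then closes the seven-membered lactone, the classical depsidone lactonisation.

Step 13
Reactants: 20 1-(benzyloxy)-6-bromo-8-methoxy-3-methyl-11H-dibenzo[b,e][1,4]dioxepin-11-one
Product: 21 1-(benzyloxy)-8-methoxy-3-methyl-6-(trimethylstannyl)-11H-dibenzo[b,e][1,4]dioxepin-11-one
Conditions: (Me3Sn)2, Pd(PPh3)4 (cat.), toluene, 100 °C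
Reagents that add atoms: hexamethylditin, C[Sn](C)(C)[Sn](C)(C)C
Why: Stille-type stannylation of the aryl bromide with zerovalent palladium runs in aprotic medium, which keeps the aryl lactone closed.

Step 14
Reactants: 21 1-(benzyloxy)-8-methoxy-3-methyl-6-(trimethylstannyl)-11H-dibenzo[b,e][1,4]dioxepin-11-one
Product: 22 [1-(benzyloxy)-8-methoxy-3-methyl-11-oxo-11H-dibenzo[b,e][1,4]dioxepin-6-yl](2,4,6-trimethylphenyl)iodonium trifluoromethanesulfonate
Conditions: MesI(OAc)2, TfOH (1.0 equiv), CH2Cl2, −40 °C; then 21, −40 → 0 °C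
Reagents that add atoms: iodomesitylene diacetate, CC(=O)OI(OC(C)=O)c1c(C)cc(C)cc1C; trifluoromethanesulfonic acid, OS(=O)(=O)C(F)(F)F
Why: ipso-Substitution of the aryl–tin bond by an electrophilic trivalent iodine reagent (iododestannylation) is a known regiospecific route to unsymmetrical diaryliodonium salts.

Step 15
Reactants: 10 1-[5-(benzyloxy)-2-bromo-3-methoxyphenyl]-3-{2,6-bis[(tert-butyldimethylsilyl)oxy]-4-methylphenyl}prop-2-yn-1-one; 22 [1-(benzyloxy)-8-methoxy-3-methyl-11-oxo-11H-dibenzo[b,e][1,4]dioxepin-6-yl](2,4,6-trimethylphenyl)iodonium trifluoromethanesulfonate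
Product: 23 1-(benzyloxy)-6-[4-(benzyloxy)-7-bromo-3-{2,6-bis[(tert-butyldimethylsilyl)oxy]-4-methylphenyl}-6-methoxy-1-oxo-1H-inden-2-yl]-8-methoxy-3-methyl-11H-dibenzo[b,e][1,4]dioxepin-11-one
Conditions: CuCl (10 mol %), 2,6-di-tert-butylpyridine (1.5 equiv), 1,2-dichloroethane, 50 °C
Reagents that add atoms: none
Why: Proposed new method: monovalent copper is oxidised by iodonium salt 22 to an electrophilic aryl species of trivalent copper, which should deliver the less hindered depsidone aryl group (mesityl stays on iodine) to C2 of the ynone, the alkyne carbon made nucleophilic by the two ortho silyloxy groups and the para methyl group of ring D; these same groups stabilise the resulting linear vinyl cation at C3. The cation is then captured by the ring A carbon that is ortho to the ketone, ortho to the benzyloxy group and para to the methoxy group, a 5-endo-dig, Nazarov-like Friedel–Crafts closure that forms the C3–C3a bond and the cyclopentenone ring, and loss of the proton to the pyridine base gives the indenone. The closest known reaction types are the copper-catalysed carboarylation of alkynes with diaryliodonium salts through vinyl cations that end in a Friedel–Crafts cyclisation, the radical addition–cyclisation of 1,3-diarylpropynones to 2-substituted 3-arylindenones, and the cyclisation of β-aroylvinyl cations in Friedel–Crafts acylations of alkynes. No stereocentre is formed. Three selectivities are needed: aryl delivery to C2 and not C3, secured by the push–pull polarisation (a cation next to the carbonyl is disfavoured); closure at the ring A carbon flanked by the benzyloxy group, secured by the bromine on the other ortho position; and no self-arylation of the diaryl ether, secured by the lactone, which holds rings C and E folded in a seven-membered ring that cannot flatten to a dibenzofuran.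

Step 16
Reactants: 23 1-(benzyloxy)-6-[4-(benzyloxy)-7-bromo-3-{2,6-bis[(tert-butyldimethylsilyl)oxy]-4-methylphenyl}-6-methoxy-1-oxo-1H-inden-2-yl]-8-methoxy-3-methyl-11H-dibenzo[b,e][1,4]dioxepin-11-one
Product: 24 methyl 2-(benzyloxy)-6-{2-[4-(benzyloxy)-7-bromo-3-(2,6-dihydroxy-4-methylphenyl)-6-methoxy-1-oxo-1H-inden-2-yl]-6-hydroxy-4-methoxyphenoxy}-4-methylbenzoate
Conditions: K2CO3, MeOH–THF, rt → 45 °C; then aq. NH4Cl
Reagents that add atoms: methanol, CO
Why: Base-catalysed methanolysis (transesterification) opens the aryl lactone at its only acyl–oxygen bond to give the ring E methyl ester and the ring C phenol, and the same medium cleaves the two aryl silyl ethers.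

Step 17
Reactants: 24 methyl 2-(benzyloxy)-6-{2-[4-(benzyloxy)-7-bromo-3-(2,6-dihydroxy-4-methylphenyl)-6-methoxy-1-oxo-1H-inden-2-yl]-6-hydroxy-4-methoxyphenoxy}-4-methylbenzoate
Product: 25 Ascomindone B
Conditions: H2 (1 atm), 10% Pd/C, NaOAc, EtOAc–MeOH, rt
Reagents that add atoms: none
Why: Hydrogenolysis over palladium should remove both benzyl ethers and the aryl bromide (NaOAc takes up HBr), while the tetrasubstituted C2=C3 bond is shielded on both faces by the ortho substituents of rings C and D.

**Compound list**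

1 | methyl 2-bromo-3-methoxybenzoate | COC(=O)c1cccc(OC)c1Br | starting material
2 | methyl 2-bromo-3-methoxy-5-(4,4,5,5-tetramethyl-1,3,2-dioxaborolan-2-yl)benzoate (formed in the flask) | COC(=O)c1cc(B2OC(C)(C)C(C)(C)O2)cc(OC)c1Br | intermediate
3 | methyl 2-bromo-5-hydroxy-3-methoxybenzoate | COC(=O)c1cc(O)cc(OC)c1Br | intermediate
4 | methyl 5-(benzyloxy)-2-bromo-3-methoxybenzoate | COC(=O)c1cc(OCc2ccccc2)cc(OC)c1Br | intermediate
5 | 5-(benzyloxy)-2-bromo-N,3-dimethoxy-N-methylbenzamide | CON(C)C(=O)c1cc(OCc2ccccc2)cc(OC)c1Br | intermediate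
6 | 2,6-dihydroxy-4-methylbenzaldehyde (atranol) | Cc1cc(O)c(C=O)c(O)c1 | starting material
7 | 2,6-bis[(tert-butyldimethylsilyl)oxy]-4-methylbenzaldehyde | Cc1cc(O[Si](C)(C)C(C)(C)C)c(C=O)c(O[Si](C)(C)C(C)(C)C)c1 | intermediate
8 | 2-(2,2-dibromoethenyl)-1,3-bis[(tert-butyldimethylsilyl)oxy]-5-methylbenzene | Cc1cc(O[Si](C)(C)C(C)(C)C)c(C=C(Br)Br)c(O[Si](C)(C)C(C)(C)C)c1 | intermediate
9 | lithium {2,6-bis[(tert-butyldimethylsilyl)oxy]-4-methylphenyl}acetylide (formed in the flask) | Cc1cc(O[Si](C)(C)C(C)(C)C)c(C#C[Li])c(O[Si](C)(C)C(C)(C)C)c1 | intermediate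
10 | 1-[5-(benzyloxy)-2-bromo-3-methoxyphenyl]-3-{2,6-bis[(tert-butyldimethylsilyl)oxy]-4-methylphenyl}prop-2-yn-1-one | COc1cc(OCc2ccccc2)cc(C(=O)C#Cc2c(O[Si](C)(C)C(C)(C)C)cc(C)cc2O[Si](C)(C)C(C)(C)C)c1Br | intermediate
11 | 3-bromo-2-hydroxy-5-methoxybenzaldehyde | COc1cc(Br)c(O)c(C=O)c1 | starting material
12 | 3-bromo-2-hydroxy-5-methoxyphenyl formate (formed in the flask) | COc1cc(Br)c(O)c(OC=O)c1 | intermediate
13 | 3-bromo-5-methoxybenzene-1,2-diol | COc1cc(O)c(O)c(Br)c1 | intermediate
14 | 2-bromo-4-methoxy-6-(methoxymethoxy)phenol | COCOc1cc(OC)cc(Br)c1O | intermediate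
15 | 2,6-difluoro-4-methylbenzaldehyde | Cc1cc(F)c(C=O)c(F)c1 | starting material
16 | 2-[2-bromo-4-methoxy-6-(methoxymethoxy)phenoxy]-6-fluoro-4-methylbenzaldehyde | COCOc1cc(OC)cc(Br)c1Oc1cc(C)cc(F)c1C=O | intermediate
17 | 2-(benzyloxy)-6-[2-bromo-4-methoxy-6-(methoxymethoxy)phenoxy]-4-methylbenzaldehyde | COCOc1cc(OC)cc(Br)c1Oc1cc(C)cc(OCc2ccccc2)c1C=O | intermediate
18 | 2-(benzyloxy)-6-[2-bromo-4-methoxy-6-(methoxymethoxy)phenoxy]-4-methylbenzoic acid | COCOc1cc(OC)cc(Br)c1Oc1cc(C)cc(OCc2ccccc2)c1C(=O)O | intermediate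
19 | 2-(benzyloxy)-6-(2-bromo-6-hydroxy-4-methoxyphenoxy)-4-methylbenzoic acid (formed in the flask) | COc1cc(O)c(Oc2cc(C)cc(OCc3ccccc3)c2C(=O)O)c(Br)c1 | intermediate
20 | 1-(benzyloxy)-6-bromo-8-methoxy-3-methyl-11H-dibenzo[b,e][1,4]dioxepin-11-one | O=C1Oc2cc(OC)cc(Br)c2Oc2cc(C)cc(OCc3ccccc3)c21 | intermediate
21 | 1-(benzyloxy)-8-methoxy-3-methyl-6-(trimethylstannyl)-11H-dibenzo[b,e][1,4]dioxepin-11-one | O=C1Oc2cc(OC)cc([Sn](C)(C)C)c2Oc2cc(C)cc(OCc3ccccc3)c21 | intermediate
22 | [1-(benzyloxy)-8-methoxy-3-methyl-11-oxo-11H-dibenzo[b,e][1,4]dioxepin-6-yl](2,4,6-trimethylphenyl)iodonium trifluoromethanesulfonate | O=C1Oc2cc(OC)cc([I+]c3c(C)cc(C)cc3C)c2Oc2cc(C)cc(OCc3ccccc3)c21.[O-]S(=O)(=O)C(F)(F)F | intermediate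
23 | 1-(benzyloxy)-6-[4-(benzyloxy)-7-bromo-3-{2,6-bis[(tert-butyldimethylsilyl)oxy]-4-methylphenyl}-6-methoxy-1-oxo-1H-inden-2-yl]-8-methoxy-3-methyl-11H-dibenzo[b,e][1,4]dioxepin-11-one | O=C1Oc2cc(OC)cc(C3=C(c4c(O[Si](C)(C)C(C)(C)C)cc(C)cc4O[Si](C)(C)C(C)(C)C)c4c(OCc5ccccc5)cc(OC)c(Br)c4C3=O)c2Oc2cc(C)cc(OCc3ccccc3)c21 | intermediate
24 | methyl 2-(benzyloxy)-6-{2-[4-(benzyloxy)-7-bromo-3-(2,6-dihydroxy-4-methylphenyl)-6-methoxy-1-oxo-1H-inden-2-yl]-6-hydroxy-4-methoxyphenoxy}-4-methylbenzoate | COC(=O)c1c(OCc2ccccc2)cc(C)cc1Oc1c(O)cc(OC)cc1C1=C(c2c(O)cc(C)cc2O)c2c(OCc3ccccc3)cc(OC)c(Br)c2C1=O | intermediate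
25 | Ascomindone B, methyl 2-{2-[3-(2,6-dihydroxy-4-methylphenyl)-4-hydroxy-6-methoxy-1-oxo-1H-inden-2-yl]-6-hydroxy-4-methoxyphenoxy}-6-hydroxy-4-methylbenzoate | COC(=O)c1c(O)cc(C)cc1Oc1c(O)cc(OC)cc1C1=C(c2c(O)cc(C)cc2O)c2c(O)cc(OC)cc2C1=O | target

**Count and risks**

Total step count: 17. Longest linear sequence: 11 steps (from 11 to 25, steps 7 to 17).

Steps most likely to fail:

1. Step 15 (Proposed new method). Aryl transfer from trivalent copper to C2 of this conjugated, hindered alkyne may be slow, so that the iodonium salt is consumed unproductively; the C3 cation may also be intercepted by triflate or lose a silyl group before ring A closes. The fallback uses known chemistry, sets out from 10 and 22 and comes back at 23. Conjugate addition of pyrrolidine to 10 (MeOH, rt) should give the enaminone F1, and mild aqueous acid (AcOH–H2O–THF) should hydrolyse it to the 1,3-diketone F2. The sodium enolate of F2 (NaH, DMF) is then C-arylated by 22 without a metal, the known arylation of β-dicarbonyl enolates by diaryliodonium salts, in which the doubly ortho-substituted mesityl group is the ligand that is not transferred to carbon; this should give the 2-aryl-1,3-diketone F3. Acid (CF3CO2H in CH2Cl2, or BF3·OEt2) then effects the known cyclodehydration of 2-aryl-1,3-diaryl-1,3-diketones to 2,3-diarylindenones. Ring A attacks the ring D ketone and closes C3–C3a; ring D has no free ortho position and the bromine again blocks the other site of ring A, so 23 should result.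

2. Step 14. Substitution at tin may be outrun by attack of the trivalent iodine reagent on the electron-rich C–H positions of the methoxy-bearing ring or by protodestannylation. The fallback sets out from 21 and comes back at 23. Iododestannylation (I2, CH2Cl2, 0 °C) should give the aryl iodide F4. One-pot oxidation (mCPBA, TsOH·H2O, MeCN) and coupling with 1,3,5-trimethoxybenzene should give the aryl(2,4,6-trimethoxyphenyl)iodonium tosylate F5, whose trimethoxyphenyl group is the ligand that stays on iodine. F5 is then used in place of 22 under the conditions of step 15.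

3. Step 17. The risk is over-reduction of the C2=C3 bond or of the ketone during hydrogenolysis, or stalling at partly debenzylated or still brominated stages. The fallback sets out from 24 and comes back at 25. Homogeneous hydrodebromination with formate (Pd(OAc)2, PPh3, HCO2H, Et3N, DMF, 60 °C) should give the debrominated bis(benzyl ether) F6. Lewis-acid debenzylation with a cation scavenger (BCl3, pentamethylbenzene, CH2Cl2, −78 °C) then removes both benzyl ethers and leaves the methyl ethers, the methyl ester and the indenone untouched.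

**Further compounds**

F1 | step 15 | (E)-1-[5-(benzyloxy)-2-bromo-3-methoxyphenyl]-3-{2,6-bis[(tert-butyldimethylsilyl)oxy]-4-methylphenyl}-3-(pyrrolidin-1-yl)prop-2-en-1-one | COc1cc(OCc2ccccc2)cc(C(=O)/C=C(/N2CCCC2)c2c(O[Si](C)(C)C(C)(C)C)cc(C)cc2O[Si](C)(C)C(C)(C)C)c1Br
F2 | step 15 | 1-[5-(benzyloxy)-2-bromo-3-methoxyphenyl]-3-{2,6-bis[(tert-butyldimethylsilyl)oxy]-4-methylphenyl}propane-1,3-dione | COc1cc(OCc2ccccc2)cc(C(=O)CC(=O)c2c(O[Si](C)(C)C(C)(C)C)cc(C)cc2O[Si](C)(C)C(C)(C)C)c1Br
F3 | step 15 | 1-[5-(benzyloxy)-2-bromo-3-methoxyphenyl]-2-[1-(benzyloxy)-8-methoxy-3-methyl-11-oxo-11H-dibenzo[b,e][1,4]dioxepin-6-yl]-3-{2,6-bis[(tert-butyldimethylsilyl)oxy]-4-methylphenyl}propane-1,3-dione (racemic, enolisable) | COc1cc(OCc2ccccc2)cc(C(=O)C(c2cc(OC)cc3OC(=O)c4c(OCc5ccccc5)cc(C)cc4Oc23)C(=O)c2c(O[Si](C)(C)C(C)(C)C)cc(C)cc2O[Si](C)(C)C(C)(C)C)c1Br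
F4 | step 14 | 1-(benzyloxy)-6-iodo-8-methoxy-3-methyl-11H-dibenzo[b,e][1,4]dioxepin-11-one | O=C1Oc2cc(OC)cc(I)c2Oc2cc(C)cc(OCc3ccccc3)c21
F5 | step 14 | [1-(benzyloxy)-8-methoxy-3-methyl-11-oxo-11H-dibenzo[b,e][1,4]dioxepin-6-yl](2,4,6-trimethoxyphenyl)iodonium 4-methylbenzenesulfonate | O=C1Oc2cc(OC)cc([I+]c3c(OC)cc(OC)cc3OC)c2Oc2cc(C)cc(OCc3ccccc3)c21.Cc1ccc(S(=O)(=O)[O-])cc1
F6 | step 17 | methyl 2-(benzyloxy)-6-{2-[4-(benzyloxy)-3-(2,6-dihydroxy-4-methylphenyl)-6-methoxy-1-oxo-1H-inden-2-yl]-6-hydroxy-4-methoxyphenoxy}-4-methylbenzoate | COC(=O)c1c(OCc2ccccc2)cc(C)cc1Oc1c(O)cc(OC)cc1C1=C(c2c(O)cc(C)cc2O)c2c(OCc3ccccc3)cc(OC)cc2C1=O
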